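(The readings stem from a simulated flask with made-up constants, and the scatter is random.)

Does more scavenger change how much substrate has reacted after 5.0 h? Turn the question round and ask what the opposite outcome would need.

| flask | substrate | reagent | scavenger | remark | time |
|---|---|---|---|---|---|
| birch | 0.10 M | 0.22 M | 0.15 M | run made earlier |  |
| larch | 0.20 M | 0.15 M | 0.15 M | run made earlier |  |
| summer | 0.10 M | 0.150 M | 0.150 M |  | 5.0 h |
| spring | 0.10 M | 0.150 M | 0.200 M |  | 5.0 h |

- birch (time / min: substrate / %, triple product / %): 8.00: 94.8, 0.9; 15.0: 91.8, 0.1; 25.0: 86.8, 0; 30.0: 85.5, 0.6; 40.0: 81.1, 0; 50.0: 78.6, 0.8; 60.0: 75.2, 0
- larch (time / min: substrate / %, triple product / %): 3.00: 98.8, 0; 10.0: 94.8, 0; 15.0: 93.2, 0.4; 25.0: 90.0, 0; 40.0: 85.6, 0.1; 50.0: 83.7, 0.4; 60.0: 81.1, 0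

(standard deviation of a reading: 0.5 percentage points)

- part of the substrate that has reacted at the end, summer
- part of the substrate that has reacted at the end, spring
- what raising the concentration of scavenger from its lowest to its highest value here does to the part of the substrate that has reacted (changes below 5 percentage points count as none) (no change / it falls / it rises)

- amounts and yields of released group count idle adduct too
- steps that have been proposed: substrate + reagent -> first product + released group; reagent + first product -> double product + released group; reagent + double product -> triple product + released group; reagent + triple product -> tetra adduct + released group; substrate + released group <-> idle adduct; scavenger + released group -> scavenged by-product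
- no earlier run changes the charge of scavenger; that part of a forecast is a guess

Write the loss of substrate as k[substrate][reagent]: scavenger stands in no proposed step that consumes substrate. Treat birch as pseudo-first-order, since one-to-one with substrate its reagent has lost about 11.3 % of its charge by 60.0 min. That reading gives 0.02159 /M/min. Call this the pace constant: the fall in ln[substrate] per minute per molar of reagent.

Carry it into summer with substrate and reagent falling one-to-one, and my reckoning gives 53.4 % reacted.

Scavenger can reach substrate through idle adduct. Count that adduct as reacted, since it is no longer free substrate. A shift of 5 percentage points then needs the idle adduct of summer and spring to differ by a share of that order. Birch at 8.00 min reads 94.8 % against the 96.3 % that k predicts, a gap of 1.5 points, which is less than 5 points. Expect no change, though no run varied scavenger, so this stays a guess.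

The forecast gives 50 % for summer and 51 % for spring, with no change: “Scavenger already covers all the released group, so more of it changes little.”

The flask gives 50.2 % for summer and 50.0 % for spring, a shift of −0.26 points, so no change, and the forecast held.

    substrate + reagent → first product + released group (k = 1.23 /M/h)
    reagent + first product → double product + released group (k = 1.14 /M/h)
    reagent + double product → triple product + released group (k = 3.11 /M/h)
    reagent + triple product → tetra adduct + released group (k = 0.475 /M/h)
    substrate + released group ⇌ idle adduct, settled at all times (K = 13.9 /M)
    scavenger + released group → scavenged by-product (k = 71.1 /M/h)

Summer at 5.00 h holds idle adduct at 1.22 % of the charge and spring at 0.779 %, a difference of 0.44 points, less than the 5 points that counts as a change. Its reagent stands at 53.6 % against the 64.4 % of the one-to-one reckoning, with double product at 8.02 % and triple product at 5.62 %. Now take the neighbour flask, summer with 0.060 M of reagent, 0.600 equiv, which makes reagent the limiting reagent. The same k gives 25.5 % reacted, and that flask gives 24.5 %.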